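## Retrosynthetic overview

- Labels: ring A = the 1,5-dihydro-2H-pyrrol-2-one (N1, C2=O, C3, C4, C5); ring B = the tetronic acid (O1, C2–C5); chain C1′–C13′ counted from C3 of ring A to C5 of ring B. The key disconnection is C3(ring A)–C1′, giving 3-bromo ring A and a complete C1′–C13′/ring B tetraene whose chain ends in the alkene C1′=C2′.
- Enabling feature: C3 is the α-carbon of the conjugated lactam C2(=O)–C3=C4, so Br2 addition/HBr loss places a halogen on C3 only, and the C3–Br bond is an activated alkenyl electrophile. C1′=C2′ is the only monosubstituted one of the five C=C bonds of the chain fragment, so 9-BBN borylates C1′ alone. Both carbons react with reversed native polarity in a one-pot hydroboration/B-alkyl Suzuki–Miyaura union.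
- Chain fragment: C5′–C6′ by alkenyl–alkenyl Suzuki coupling ((E,E)-diene), C11′=C12′ by (Z)-selective iodo-olefination, C12′–C13′ by copper-catalysed alkenyl-Grignard opening of methyl (S)-glycidate. All three stereocentres come from the chiral pool: (S)-β-citronellene for C8′, the glycidate for C5 of ring B, (S)-2-methylbutylamine for the N-side chain.
- Ring order: ring A first (amine plus masked butenedial, then C3 bromination); ring B by Dieckmann cyclisation in the chain fragment, masked as its 2-(trimethylsilyl)ethyl ether; then the C3–C1′ union; fluoride unmasking of ring B ends the route.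

Key step: step 13

Remark on the chemistry: (S)-2-methylbutan-1-amine, (S)-β-citronellene and methyl (S)-glycidate are taken as commercial single enantiomers, and 2,5-dimethoxy-2,5-dihydrofuran as the commercial cis/trans mixture, both isomers of which hydrolyse to the same dialdehyde.

## Route

Step 1
Reactants: 1 (2S)-2-methylbutan-1-amine; 2 2,5-dimethoxy-2,5-dihydrofuran
Product: 3 1-[(2S)-2-methylbutyl]-1,5-dihydro-2H-pyrrol-2-one
Conditions: dilute aq. HCl, rt, 16 h
Reagents that add atoms: none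
Why: Acid hydrolysis of the bis-acetal unmasks (Z)-but-2-enedial, which condenses with the primary amine to a 2-hydroxypyrrole that settles as its conjugated lactam tautomer (the known one-step 2,5-dimethoxy-2,5-dihydrofuran route to N-substituted 1,5-dihydropyrrol-2-ones), while the side-chain stereocentre, remote from any activating group, is carried over unchanged.

Step 2
Reactants: 3 1-[(2S)-2-methylbutyl]-1,5-dihydro-2H-pyrrol-2-one
Product: 5 3-bromo-1-[(2S)-2-methylbutyl]-1,5-dihydro-2H-pyrrol-2-one, via trans-3,4-dibromopyrrolidinone 4 (not isolated)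
Conditions: Br2 (1.05 equiv), CH2Cl2, 0 °C; then Et3N (2.5 equiv), 0 °C → rt
Reagents that add atoms: bromine, BrBr
Why: Bromination–dehydrobromination of an α,β-unsaturated lactam, in which anti addition of Br2 across C3=C4 gives the dibromide and Et3N then removes the acidic C3–H and expels the C4 bromide (E1cB), so that bromine remains on C3 only.

Step 3
Reactants: 6 (3S)-3,7-dimethylocta-1,6-diene ((S)-β-citronellene)
Product: 8 (4S)-4-methylhex-5-en-1-ol, via (4S)-4-methylhex-5-enal 7 (not isolated)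
Conditions: O3 (1 equiv, Sudan Red 7B end point), CH2Cl2/MeOH, −78 °C; then NaBH4, −78 → 0 °C
Reagents that add atoms: ozone, [O-][O+]=O
Why: Chemoselective ozonolysis with reductive work-up, in which the electrophilic ozone consumes the electron-rich trisubstituted C6=C7 bond much faster than the monosubstituted vinyl group and NaBH4 reduces the carbonyl and peroxidic intermediates to the primary alcohol, the stereocentre of 6 becoming C4 of 8 without being touched.

Step 4
Reactants: 8 (4S)-4-methylhex-5-en-1-ol; 9 4,4,5,5-tetramethyl-2-vinyl-1,3,2-dioxaborolane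
Product: 10 (4S,5E)-4-methyl-6-(4,4,5,5-tetramethyl-1,3,2-dioxaborolan-2-yl)hex-5-en-1-ol
Conditions: second-generation Grubbs catalyst RuCl2(=CHPh)(H2IMes)(PCy3) (3 mol %), 9 (2.5 equiv), CH2Cl2, 40 °C
Reagents that add atoms: none
Why: Olefin cross-metathesis of a terminal alkene with vinyl-Bpin, expected to give the (E)-alkenylboronate under thermodynamic control reinforced by the allylic methyl branch, and placed at this stage because 8 has no second alkene that could ring-close.

Step 5
Reactants: 11 pent-1-en-4-yne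
Product: 13 (1E)-1-iodo-2-methylpenta-1,4-diene, via alkenylalane 12 (not isolated)
Conditions: Me3Al (2 equiv), Cp2ZrCl2 (0.2 equiv), CH2Cl2, 0 °C → rt; then I2, THF, −30 → 0 °C
Reagents that add atoms: trimethylaluminium, C[Al](C)C; iodine, II
Why: Negishi zirconium-catalysed carboalumination, in which Me–Al adds syn across the terminal alkyne (methyl to the internal carbon, aluminium to the terminus) and iodine cleaves the C–Al bond with retention to the (E)-iodide, the isolated terminal alkene being far less reactive toward carbometalation.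

Step 6
Reactants: 10 (4S,5E)-4-methyl-6-(4,4,5,5-tetramethyl-1,3,2-dioxaborolan-2-yl)hex-5-en-1-ol; 13 (1E)-1-iodo-2-methylpenta-1,4-diene
Product: 14 (4S,5E,7E)-4,8-dimethylundeca-5,7,10-trien-1-ol
Conditions: PdCl2(dppf)·CH2Cl2 (5 mol %), K3PO4 (3 equiv, aq.), THF, rt
Reagents that add atoms: none
Why: Suzuki–Miyaura alkenyl–alkenyl coupling, stereoretentive at both partners, should give the (5E,7E)-diene and tolerates the free alcohol and the remote terminal alkene.

Step 7
Reactants: 14 (4S,5E,7E)-4,8-dimethylundeca-5,7,10-trien-1-ol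
Product: 15 (4S,5E,7E)-4,8-dimethylundeca-5,7,10-trienal
Conditions: TEMPO (10 mol %), PhI(OAc)2 (1.1 equiv), CH2Cl2, rt
Reagents that add atoms: none
Why: TEMPO/PhI(OAc)2 oxidation through the oxoammonium salt stops at the aldehyde, leaves the diene and the skipped terminal alkene alone, and cannot epimerise C4, which is γ to the new carbonyl.

Step 8
Reactants: 15 (4S,5E,7E)-4,8-dimethylundeca-5,7,10-trienal
Product: 16 (4E,6E,8S,11Z)-12-iodo-4,8-dimethyltrideca-1,4,6,11-tetraene
Conditions: [Ph3PEt]I, n-BuLi, THF, rt; I2, −78 °C; NaN(SiMe3)2, −20 °C; then 15, −78 °C → rt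
Reagents that add atoms: ethyltriphenylphosphonium iodide, CC[P+](c1ccccc1)(c1ccccc1)c1ccccc1.[I-]; iodine, II
Why: Stork–Zhao-type Wittig olefination with (1-iodoethylidene)triphenylphosphorane, a non-stabilised α-iodo ylide that reacts under kinetic control through the cis-oxaphosphetane and should give predominantly the (Z)-iodoalkene (iodine cis to the chain).

Step 9
Reactants: 16 (4E,6E,8S,11Z)-12-iodo-4,8-dimethyltrideca-1,4,6,11-tetraene; 17 methyl (2S)-oxirane-2-carboxylate
Product: 20 methyl (2S,4Z,8S,9E,11E)-2-hydroxy-4,8,12-trimethylpentadeca-4,9,11,14-tetraenoate, via alkenyllithium 18 (not isolated), via alkenylmagnesium bromide 19 (not isolated)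
Conditions: t-BuLi (2.05 equiv), Et2O, −78 °C; MgBr2·OEt2 (1.1 equiv), −78 → −40 °C; CuBr·SMe2 (10 mol %), 17, THF, −40 → −20 °C; aq. NH4Cl
Reagents that add atoms: none
Why: Iodine–lithium exchange with retention of alkene geometry, transmetalation to magnesium and copper-catalysed SN2 opening of the glycidate at its unsubstituted C3 should give the α-hydroxy ester, in which the (2S) carbinol is the untouched C2 stereocentre of 17 and the (4Z) geometry is that of the alkenyl iodide.

Step 10
Reactants: 20 methyl (2S,4Z,8S,9E,11E)-2-hydroxy-4,8,12-trimethylpentadeca-4,9,11,14-tetraenoate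
Product: 21 methyl (2S,4Z,8S,9E,11E)-4,8,12-trimethyl-2-(propanoyloxy)pentadeca-4,9,11,14-tetraenoate
Conditions: (EtCO)2O (1.5 equiv), Et3N, DMAP (5 mol %), CH2Cl2, 0 °C → rt
Reagents that add atoms: propanoic anhydride, CCC(=O)OC(=O)CC
Why: DMAP-catalysed O-acylation of the secondary alcohol, which does not touch the stereocentre.

Step 11
Reactants: 21 methyl (2S,4Z,8S,9E,11E)-4,8,12-trimethyl-2-(propanoyloxy)pentadeca-4,9,11,14-tetraenoate
Product: 22 (5S)-4-hydroxy-3-methyl-5-[(2Z,6S,7E,9E)-2,6,10-trimethyltrideca-2,7,9,12-tetraen-1-yl]furan-2(5H)-one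
Conditions: LiN(SiMe3)2 (2.5 equiv), THF, −78 → 0 °C; then 1 M HCl
Reagents that add atoms: none
Why: Lacey–Dieckmann cyclisation, in which the propanoate enolate attacks the methyl ester (5-exo-trig) and expels methoxide to close ring B, and the tetronate anion formed at once is no longer enolisable at C5, so the (S) configuration from step 9 should be preserved.

Step 12
Reactants: 22 (5S)-4-hydroxy-3-methyl-5-[(2Z,6S,7E,9E)-2,6,10-trimethyltrideca-2,7,9,12-tetraen-1-yl]furan-2(5H)-one
Product: 23 (5S)-3-methyl-4-[2-(trimethylsilyl)ethoxy]-5-[(2Z,6S,7E,9E)-2,6,10-trimethyltrideca-2,7,9,12-tetraen-1-yl]furan-2(5H)-one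
Conditions: PPh3, DIAD (betaine preformed at 0 °C), 2-(trimethylsilyl)ethanol, THF, 0 °C → rt
Reagents that add atoms: 2-(trimethylsilyl)ethanol, C[Si](C)(C)CCO
Why: Mitsunobu O-alkylation, in which the acidic tetronic acid (pKa about 4) protonates the preformed betaine and its anion is alkylated regioselectively at O4 by the alkoxyphosphonium salt, giving a fluoride-labile ether that masks the acidic OH during the borane and palladium chemistry.

Step 13
Reactants: 23 (5S)-3-methyl-4-[2-(trimethylsilyl)ethoxy]-5-[(2Z,6S,7E,9E)-2,6,10-trimethyltrideca-2,7,9,12-tetraen-1-yl]furan-2(5H)-one; 5 3-bromo-1-[(2S)-2-methylbutyl]-1,5-dihydro-2H-pyrrol-2-one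
Product: 25 (5S)-3-methyl-5-[(2Z,6S,7E,9E)-2,6,10-trimethyl-13-{1-[(2S)-2-methylbutyl]-2-oxo-2,5-dihydro-1H-pyrrol-3-yl}trideca-2,7,9-trien-1-yl]-4-[2-(trimethylsilyl)ethoxy]furan-2(5H)-one, via B-alkyl-9-BBN 24 (not isolated)
Conditions: 9-BBN (0.5 M in THF, 1.3 equiv), THF, 0 °C → rt; then 5 (1.2 equiv), PdCl2(dppf)·CH2Cl2 (5 mol %), AsPh3 (5 mol %), Cs2CO3 (3 equiv), DMF/H2O, rt → 40 °C
Reagents that add atoms: none
Why: 9-BBN adds B–H syn and anti-Markovnikov to C1′=C2′, placing boron on C1′; after addition of aqueous carbonate the alkyl(hydroxy)borate transfers its primary alkyl group to the alkenylpalladium bromide formed by oxidative addition of zerovalent palladium (generated from PdCl2(dppf)) into the C3–Br bond of ring A, and reductive elimination forms C3–C1′. The closest known reaction type is the B-alkyl Suzuki–Miyaura coupling of α-halo enones and other electron-poor alkenyl halides with 9-alkyl-9-BBN reagents made in situ from terminal alkenes, a standard late fragment union in polyene synthesis. No ring is closed and no stereocentre is created: the position of the C3=C4 double bond is fixed by the alkenyl bromide, and the stereocentres at C8′, at C5 of ring B and in the N-side chain are remote and not enolisable under carbonate. The step needs hydroboration of one out of five C=C bonds of 23, which is secured because C1′=C2′ is the only monosubstituted alkene (9-BBN is far more reactive toward such alkenes than toward 1,2-disubstituted, trisubstituted or conjugated ones) and because ring A, with its own C3=C4 bond, is added only after the B–H reagent has been consumed or quenched by water. It also needs reductive elimination to outrun β-hydride elimination of the alkylpalladium intermediate, which the wide bite angle of dppf and the electron-poor alkenyl partner favour. In this union C3, natively the nucleophilic α-carbon of the lactam, reacts as the electrophile and C1′, a plain alkene carbon, as the nucleophile, so neither fragment carries an organometallic or a leaving group through the earlier steps.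

Step 14
Reactants: 25 (5S)-3-methyl-5-[(2Z,6S,7E,9E)-2,6,10-trimethyl-13-{1-[(2S)-2-methylbutyl]-2-oxo-2,5-dihydro-1H-pyrrol-3-yl}trideca-2,7,9-trien-1-yl]-4-[2-(trimethylsilyl)ethoxy]furan-2(5H)-one
Product: 26 (5S)-4-hydroxy-3-methyl-5-[(2Z,6S,7E,9E)-2,6,10-trimethyl-13-{1-[(2S)-2-methylbutyl]-2-oxo-2,5-dihydro-1H-pyrrol-3-yl}trideca-2,7,9-trien-1-yl]furan-2(5H)-one
Conditions: Bu4NF (3 equiv), THF, 0 °C → rt; then dilute aq. HCl
Reagents that add atoms: none
Why: Fluoride attacks silicon and triggers β-elimination of ethene and Me3SiF, releasing the tetronate (a leaving group comparable to a carboxylate), which is protonated on acidic work-up, under conditions mild enough to leave ring A, the triene and all stereocentres untouched.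

## Compound list

1 | (2S)-2-methylbutan-1-amine | CC[C@H](C)CN | starting material
2 | 2,5-dimethoxy-2,5-dihydrofuran (cis/trans mixture) | COC1C=CC(OC)O1 | starting material
3 | 1-[(2S)-2-methylbutyl]-1,5-dihydro-2H-pyrrol-2-one | CC[C@H](C)CN1CC=CC1=O | intermediate
4 | trans-3,4-dibromo-1-[(2S)-2-methylbutyl]pyrrolidin-2-one (both trans diastereomers, ring centres left undefined) | CC[C@H](C)CN1CC(Br)C(Br)C1=O | intermediate (not isolated)
5 | 3-bromo-1-[(2S)-2-methylbutyl]-1,5-dihydro-2H-pyrrol-2-one | CC[C@H](C)CN1CC=C(Br)C1=O | intermediate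
6 | (3S)-3,7-dimethylocta-1,6-diene ((S)-β-citronellene) | C=C[C@@H](C)CCC=C(C)C | starting material
7 | (4S)-4-methylhex-5-enal | C=C[C@@H](C)CCC=O | intermediate (not isolated)
8 | (4S)-4-methylhex-5-en-1-ol | C=C[C@@H](C)CCCO | intermediate
9 | 4,4,5,5-tetramethyl-2-vinyl-1,3,2-dioxaborolane | C=CB1OC(C)(C)C(C)(C)O1 | starting material
10 | (4S,5E)-4-methyl-6-(4,4,5,5-tetramethyl-1,3,2-dioxaborolan-2-yl)hex-5-en-1-ol | OCCC[C@H](C)/C=C/B1OC(C)(C)C(C)(C)O1 | intermediate
11 | pent-1-en-4-yne | C=CCC#C | starting material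
12 | dimethyl[(1E)-2-methylpenta-1,4-dien-1-yl]alumane | C=CC/C(C)=C/[Al](C)C | intermediate (not isolated)
13 | (1E)-1-iodo-2-methylpenta-1,4-diene | C=CC/C(C)=C/I | intermediate
14 | (4S,5E,7E)-4,8-dimethylundeca-5,7,10-trien-1-ol | C=CC/C(C)=C/C=C/[C@@H](C)CCCO | intermediate
15 | (4S,5E,7E)-4,8-dimethylundeca-5,7,10-trienal | C=CC/C(C)=C/C=C/[C@@H](C)CCC=O | intermediate
16 | (4E,6E,8S,11Z)-12-iodo-4,8-dimethyltrideca-1,4,6,11-tetraene | C=CC/C(C)=C/C=C/[C@@H](C)CC/C=C(/C)I | intermediate
17 | methyl (2S)-oxirane-2-carboxylate | COC(=O)[C@@H]1CO1 | starting material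
18 | [(2E,6S,7E,9E)-6,10-dimethyltrideca-2,7,9,12-tetraen-2-yl]lithium (Li in the place of the iodine of 16, geometry retained) | C=CC/C(C)=C/C=C/[C@@H](C)CC/C=C(/C)[Li] | intermediate (not isolated)
19 | bromo[(2Z,6S,7E,9E)-6,10-dimethyltrideca-2,7,9,12-tetraen-2-yl]magnesium | C=CC/C(C)=C/C=C/[C@@H](C)CC/C=C(/C)[Mg]Br | intermediate (not isolated)
20 | methyl (2S,4Z,8S,9E,11E)-2-hydroxy-4,8,12-trimethylpentadeca-4,9,11,14-tetraenoate | C=CC/C(C)=C/C=C/[C@@H](C)CC/C=C(/C)C[C@H](O)C(=O)OC | intermediate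
21 | methyl (2S,4Z,8S,9E,11E)-4,8,12-trimethyl-2-(propanoyloxy)pentadeca-4,9,11,14-tetraenoate | C=CC/C(C)=C/C=C/[C@@H](C)CC/C=C(/C)C[C@H](OC(=O)CC)C(=O)OC | intermediate
22 | (5S)-4-hydroxy-3-methyl-5-[(2Z,6S,7E,9E)-2,6,10-trimethyltrideca-2,7,9,12-tetraen-1-yl]furan-2(5H)-one | C=CC/C(C)=C/C=C/[C@@H](C)CC/C=C(/C)C[C@@H]1OC(=O)C(C)=C1O | intermediate
23 | (5S)-3-methyl-4-[2-(trimethylsilyl)ethoxy]-5-[(2Z,6S,7E,9E)-2,6,10-trimethyltrideca-2,7,9,12-tetraen-1-yl]furan-2(5H)-one | C=CC/C(C)=C/C=C/[C@@H](C)CC/C=C(/C)C[C@@H]1OC(=O)C(C)=C1OCC[Si](C)(C)C | intermediate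
24 | (5S)-5-[(2Z,6S,7E,9E)-13-(9-borabicyclo[3.3.1]nonan-9-yl)-2,6,10-trimethyltrideca-2,7,9-trien-1-yl]-3-methyl-4-[2-(trimethylsilyl)ethoxy]furan-2(5H)-one | B1(CCC/C(C)=C/C=C/[C@@H](C)CC/C=C(/C)C[C@@H]2OC(=O)C(C)=C2OCC[Si](C)(C)C)C3CCCC1CCC3 | intermediate (not isolated)
25 | (5S)-3-methyl-5-[(2Z,6S,7E,9E)-2,6,10-trimethyl-13-{1-[(2S)-2-methylbutyl]-2-oxo-2,5-dihydro-1H-pyrrol-3-yl}trideca-2,7,9-trien-1-yl]-4-[2-(trimethylsilyl)ethoxy]furan-2(5H)-one | CC[C@H](C)CN1CC=C(CCC/C(C)=C/C=C/[C@@H](C)CC/C=C(/C)C[C@@H]2OC(=O)C(C)=C2OCC[Si](C)(C)C)C1=O | intermediate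
26 | (5S)-4-hydroxy-3-methyl-5-[(2Z,6S,7E,9E)-2,6,10-trimethyl-13-{1-[(2S)-2-methylbutyl]-2-oxo-2,5-dihydro-1H-pyrrol-3-yl}trideca-2,7,9-trien-1-yl]furan-2(5H)-one | CC[C@H](C)CN1CC=C(CCC/C(C)=C/C=C/[C@@H](C)CC/C=C(/C)C[C@@H]2OC(=O)C(C)=C2O)C1=O | target

## Step count and risks

Total step count: 14.
Longest linear sequence: 11 steps (from 6: steps 3, 4 and 6–14).

Steps most likely to fail:

1. Step 13. The hydroboration may not stay fully on C1′=C2′ (B–H addition to the diene terminus), or transmetalation of the alkylborate may be slow enough for β-hydride elimination, protodeboronation or base-induced decomposition of the bromolactam to compete. The fallback separates hydroboration from coupling and replaces boron by zinc. It sets out from 23 and comes back at 25.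
   - 23 is hydroborated with 9-BBN (through borane 24) and oxidised with NaBO3·4H2O to the primary alcohol F1.
   - I2/PPh3/imidazole converts it to the primary iodide F2.
   - LiCl-assisted insertion of zinc dust (THF, 25–40 °C) gives the alkylzinc iodide F3.
   - A base-free Negishi coupling of F3 with bromolactam 5 (Pd2(dba)3/SPhos, THF, rt) should give 25.

2. Step 9. The alkenyl metal may add to the ester carbonyl of the glycidate, or the alkenyllithium may deprotonate the doubly allylic C3′ position before transmetalation. The fallback keeps the ester away from the organometallic. It sets out from 16 and comes back at 21.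
   - The alkenylmagnesium bromide 19, made from 16 as before (through 18), opens tert-butyl(dimethyl)[(2S)-oxiran-2-ylmethoxy]silane under the same CuBr·SMe2 catalysis at the epoxide CH2 to give the silyl ether alcohol F4; the epoxide stereocentre becomes the (2S) carbinol.
   - Propanoic anhydride/DMAP gives the propanoate F5.
   - HF·pyridine (THF, 0 °C) removes the silyl group to give the primary alcohol F6.
   - TEMPO/PhI(OAc)2 in MeCN/H2O oxidises it to the carboxylic acid F7.
   - Me3SiCHN2 (MeOH/toluene) gives 21.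

3. Step 8. The iodo ylide may partly lose iodine or decompose, and (Z)-selectivity may be incomplete. The fallback builds the (Z)-alkene by a Horner–Wadsworth–Emmons variant and the C5 stereocentre by auxiliary-controlled alkylation. It sets out from 15 and comes back at 20.
   - Still–Gennari olefination of 15 with methyl 2-[bis(2,2,2-trifluoroethoxy)phosphoryl]propanoate (KN(SiMe3)2, 18-crown-6, THF, −78 °C) gives the (Z)-enoate F8.
   - i-Bu2AlH (CH2Cl2, −78 °C) gives the allylic alcohol F9.
   - CBr4/PPh3 gives the allylic bromide F10.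
   - F10 alkylates the sodium enolate of (4R)-4-benzyl-3-{[(4-methoxybenzyl)oxy]acetyl}-1,3-oxazolidin-2-one (NaN(SiMe3)2, THF, −78 → −45 °C) to give the imide F11; the (2S) centre is set by attack anti to the benzyl group of the chelated (Z)-enolate.
   - NaOMe/MeOH (0 °C) gives the methyl ester F12.
   - DDQ (CH2Cl2/pH 7 buffer, 0 °C) removes the 4-methoxybenzyl group to give 20.

## Further compounds

F1 | step 13 | (5S)-5-[(2Z,6S,7E,9E)-13-hydroxy-2,6,10-trimethyltrideca-2,7,9-trien-1-yl]-3-methyl-4-[2-(trimethylsilyl)ethoxy]furan-2(5H)-one | OCCC/C(C)=C/C=C/[C@@H](C)CC/C=C(/C)C[C@@H]1OC(=O)C(C)=C1OCC[Si](C)(C)C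
F2 | step 13 | (5S)-5-[(2Z,6S,7E,9E)-13-iodo-2,6,10-trimethyltrideca-2,7,9-trien-1-yl]-3-methyl-4-[2-(trimethylsilyl)ethoxy]furan-2(5H)-one | ICCC/C(C)=C/C=C/[C@@H](C)CC/C=C(/C)C[C@@H]1OC(=O)C(C)=C1OCC[Si](C)(C)C
F3 | step 13 | {(4E,6E,8S,11Z)-4,8,12-trimethyl-13-[(2S)-4-methyl-5-oxo-3-[2-(trimethylsilyl)ethoxy]-2,5-dihydrofuran-2-yl]trideca-4,6,11-trien-1-yl}zinc iodide | I[Zn]CCC/C(C)=C/C=C/[C@@H](C)CC/C=C(/C)C[C@@H]1OC(=O)C(C)=C1OCC[Si](C)(C)C
F4 | step 9 | (2S,4Z,8S,9E,11E)-1-{[tert-butyl(dimethyl)silyl]oxy}-4,8,12-trimethylpentadeca-4,9,11,14-tetraen-2-ol | C=CC/C(C)=C/C=C/[C@@H](C)CC/C=C(/C)C[C@H](O)CO[Si](C)(C)C(C)(C)C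
F5 | step 9 | (2S,4Z,8S,9E,11E)-1-{[tert-butyl(dimethyl)silyl]oxy}-4,8,12-trimethylpentadeca-4,9,11,14-tetraen-2-yl propanoate | C=CC/C(C)=C/C=C/[C@@H](C)CC/C=C(/C)C[C@H](OC(=O)CC)CO[Si](C)(C)C(C)(C)C
F6 | step 9 | (2S,4Z,8S,9E,11E)-1-hydroxy-4,8,12-trimethylpentadeca-4,9,11,14-tetraen-2-yl propanoate | C=CC/C(C)=C/C=C/[C@@H](C)CC/C=C(/C)C[C@H](OC(=O)CC)CO
F7 | step 9 | (2S,4Z,8S,9E,11E)-4,8,12-trimethyl-2-(propanoyloxy)pentadeca-4,9,11,14-tetraenoic acid | C=CC/C(C)=C/C=C/[C@@H](C)CC/C=C(/C)C[C@H](OC(=O)CC)C(O)=O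
F8 | step 8 | methyl (2Z,6S,7E,9E)-2,6,10-trimethyltrideca-2,7,9,12-tetraenoate | C=CC/C(C)=C/C=C/[C@@H](C)CC/C=C(/C)C(=O)OC
F9 | step 8 | (2Z,6S,7E,9E)-2,6,10-trimethyltrideca-2,7,9,12-tetraen-1-ol | C=CC/C(C)=C/C=C/[C@@H](C)CC/C=C(/C)CO
F10 | step 8 | (4E,6E,8S,11Z)-13-bromo-4,8,12-trimethyltrideca-1,4,6,11-tetraene | C=CC/C(C)=C/C=C/[C@@H](C)CC/C=C(/C)CBr
F11 | step 8 | (4R)-4-benzyl-3-{(2S,4Z,8S,9E,11E)-2-[(4-methoxybenzyl)oxy]-4,8,12-trimethylpentadeca-4,9,11,14-tetraenoyl}-1,3-oxazolidin-2-one | C=CC/C(C)=C/C=C/[C@@H](C)CC/C=C(/C)C[C@H](OCc1ccc(OC)cc1)C(=O)N1[C@H](Cc2ccccc2)COC1=O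
F12 | step 8 | methyl (2S,4Z,8S,9E,11E)-2-[(4-methoxybenzyl)oxy]-4,8,12-trimethylpentadeca-4,9,11,14-tetraenoate | C=CC/C(C)=C/C=C/[C@@H](C)CC/C=C(/C)C[C@H](OCc1ccc(OC)cc1)C(=O)OC
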